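| setting | ochre | grey | teal | zeta | gamma |
|---|---|---|---|---|---|
| electrophile | 0.27 M | 0.27 M | 0.27 M | 0.27 M | 0.27 M |
| nucleophile | 0.80 equiv | 0.80 equiv | 0.80 equiv | 0.800 equiv | 0.800 equiv |
| free base | 0.38 equiv (fed, over 8.0 h) | 0.52 equiv (fed, over 8.0 h) | 0.64 equiv (fed, over 8.0 h) | 0.500 equiv (fed, over 8.0 h) | 0.650 equiv (fed, over 8.0 h) |
| protic impurity | 0.0135 M | 0.0135 M | 0.0135 M | 0.0135 M | 0.0135 M |
| remark | run made earlier | run made earlier | run made earlier |  |  |
| time |  |  |  | 10 h | 10 h |

| run | time / h | electrophile / % | target / % |
|---|---|---|---|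
| ochre | 0.500 | 98.0 | 1.6 |
| ochre | 1.00 | 95.3 | 3.9 |
| ochre | 2.00 | 89.7 | 4.1 |
| ochre | 4.00 | 83.8 | 5.8 |
| ochre | 8.00 | 69.3 | 5.5 |
| grey | 1.33 | 94.3 | 1.7 |
| grey | 3.00 | 86.6 | 4.4 |
| grey | 4.00 | 83.5 | 6.6 |
| grey | 6.00 | 75.1 | 6.2 |
| grey | 8.00 | 69.5 | 6.6 |
| teal | 0.500 | 96.6 | 1.3 |
| teal | 1.00 | 97.1 | 3.0 |
| teal | 2.00 | 91.2 | 4.2 |
| teal | 4.00 | 82.7 | 5.2 |
| teal | 8.00 | 68.2 | 4.7 |

(each reading ± 1 percentage point)



* part of the electrophile that has reacted at the end, zeta
* part of the electrophile that has reacted at the end, gamma
* what raising the equivalents of free base from its lowest to its highest value here does to the part of the electrophile that has reacted (changes below 5 percentage points count as none) (no change / it rises / it falls)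

1. I had to read zeta and gamma at 10 h, which is 2.00 h after the feed of free base ends, so I needed a quantity that could be carried beyond the last reading at 8.00 h.

2. I first asked whether free base mattered to the electrophile. At 8.00 h, ochre, fed 0.38 equiv, kept 69.3 % of its charge, and teal, fed 0.64 equiv, kept 68.2 %. That gap of 1.1 percentage points is smaller than the 5 points that counts as a change, so I expected no change in the trend and pooled the runs.

3. With grey at 69.5 %, the mean fraction left was 69.0 %.

4. From this I took the half-time of the electrophile, the time in which the fraction left halves if it falls by the same factor in equal intervals, an apparent first-order reading: 14.9 h.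

5. The reading time is 0.671 half-times, which leaves 62.9 % and gives 37.1 % reacted. That first-order figure was my own reckoning for both flasks.

6. The weak link was the shape of the curve. Ochre's last interval alone gave a half-time of 14.6 h, so the loss had not slowed by then. A straight line through the pooled loss gave 38.8 %, so the choice of shape moved my number little. No run showed the time after the feed, and that remained an assumption.

The forecast, a separate judgement standing 0.40 points above my own figure, gave 37.5 % for zeta, 37.5 % for gamma and no change, with the caution “This assumes the rate doesn't collapse once feeding stops”.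

Zeta gave 37.5 % and gamma 37.8 %, and the trend was no change, with a change of 0.32 points.

    electrophile + nucleophile → acid set free + target (k = 0.170 M⁻¹ h⁻¹)
    nucleophile + protic impurity → quenched reagent (k = 8.60 M⁻¹ h⁻¹)
    acid set free + free base ⇌ salt of the base, settled at all times (K = 16000 M⁻¹)
    electrophile + target → side product (k = 1.60 M⁻¹ h⁻¹)
    nucleophile + acid set free ⇌ protonated nucleophile, settled at all times (K = 6700 M⁻¹)

At 10.0 h, zeta still held 72.1 % of its charged free base and gamma 76.2 %. The half-time of 14.9 h fell 0.40 points short of zeta's result. Carried to zeta read at 25 h, it gives 68.7 % reacted, and that flask holds 63.7 %.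

The runs were computed for substances that don't exist.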